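The oxane ring (O1, C2 aryl, C3, C4 OH, C5, C6 arylethyl) is a 2,6-cis-tetrahydropyran-4-ol; its C4 oxygen and C3 branch are read as a C3=C4 silyl enol ether, so the ring is cut at O1–C2 and C5–C6 into aldehyde 3 and 2-siloxydiene 18. One chromium-catalysed hetero-Diels–Alder reaction forms both bonds, closes the ring and sets C2 and C6 cis. Diene 18 carries the (E)-aryl terminus and the complete Ca side chain with both stereocentres; it is built through a Weinreb amide, a latent methyl ketone, so that C3 is the only enolisable carbon when the arylidene is installed. Phenols travel as TIPS ethers, the carbinol as a TBS ether.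

Key step: step 14

Abbreviations: Ar = 4-(triisopropylsilyloxy)phenyl; TIPS = triisopropylsilyl; TBS = tert-butyldimethylsilyl; Ca = the styryl-bearing carbon on C3; [CrCl(L)] = chromium chloride complex of L, the dianion of the Schiff base from 3-(1-adamantyl)-2-hydroxy-5-methylbenzaldehyde and (1R,2S)-1-aminoindan-2-ol.

Assumption: the usual sense of induction is taken for the three chiral reagents ((+)-Ipc2B(allyl) gives the (S)-carbinol, (S)-BINAP/rhodium gives (3R)-13, the (1R,2S)-chromium catalyst gives C6 (S)); should one prove opposite, its antipode is used with no other change.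

Step 1
Reactants: 1 methyl 3-(4-hydroxyphenyl)propanoate
Product: 2 methyl 3-Ar-propanoate
Conditions: TIPSCl, imidazole, DMF, rt
Reagents that add atoms: triisopropylsilyl chloride, CC(C)[Si](Cl)(C(C)C)C(C)C
Why: Imidazole-promoted O-silylation of a phenol is routine, and the aryl TIPS ether is chosen because it withstands the bases and nucleophiles used later better than an aryl TBS ether yet falls to fluoride at the end.

Step 2
Reactants: 2 methyl 3-Ar-propanoate
Product: 3 3-Ar-propanal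
Conditions: i-Bu2AlH (1.1 equiv), CH2Cl2, −78 °C
Reagents that add atoms: none
Why: Partial ester reduction with i-Bu2AlH should stop at the aldehyde because the tetrahedral aluminium hemiacetal is stable at −78 °C and collapses only on work-up.

Step 3
Reactants: 3 3-Ar-propanal
Product: 4 (3S)-1-Ar-hex-5-en-3-ol
Conditions: (+)-Ipc2B(CH2CH=CH2), Et2O, −78 °C; then HOCH2CH2NH2, rt
Reagents that add atoms: (+)-B-allyldiisopinocampheylborane (from (−)-α-pinene), C=CCB([C@H]1C[C@H]2C[C@@H]([C@@H]1C)C2(C)C)[C@H]1C[C@H]2C[C@@H]([C@@H]1C)C2(C)C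
Why: Brown allylboration passes through a closed chair transition state in which the isopinocampheyl groups direct allyl transfer to one aldehyde face, so the (S)-carbinol is set by the reagent.

Step 4
Reactants: 4 (3S)-1-Ar-hex-5-en-3-ol
Product: 5 (3S)-1-Ar-3-(tert-butyldimethylsilyloxy)hex-5-ene
Conditions: TBSCl, imidazole, DMF, rt
Reagents that add atoms: tert-butyldimethylsilyl chloride, CC(C)(C)[Si](C)(C)Cl
Why: Silylation of the secondary alcohol gives a TBS ether that survives every later step up to the final fluoride treatment, and the stereocentre is not touched.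

Step 5
Reactants: 5 (3S)-1-Ar-3-(tert-butyldimethylsilyloxy)hex-5-ene; 6 N-methoxy-N-methylprop-2-enamide (3 equiv)
Product: 7 (2E,5S)-5-(tert-butyldimethylsilyloxy)-N-methoxy-N-methyl-7-Ar-hept-2-enamide
Conditions: second-generation Hoveyda–Grubbs catalyst (5 mol %), CH2Cl2, 40 °C
Reagents that add atoms: none
Why: Olefin cross-metathesis of a terminal alkene with an electron-poor acrylamide favours the cross product, and secondary metathesis should equilibrate it to the (E)-enamide.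

Step 6
Reactants: 8 4-hydroxybenzaldehyde
Product: 9 4-(triisopropylsilyloxy)benzaldehyde
Conditions: TIPSCl, imidazole, DMF, rt
Reagents that add atoms: triisopropylsilyl chloride, CC(C)[Si](Cl)(C(C)C)C(C)C
Why: Phenol O-silylation as in step 1 gives the non-enolisable aldehyde that serves both the alkyne synthesis and the later aldol step.

Step 7
Reactants: 9 4-(triisopropylsilyloxy)benzaldehyde
Product: 10 1-ethynyl-4-(triisopropylsilyloxy)benzene
Conditions: Me3SiCHN2, LiN(i-Pr)2, THF, −78 °C → rt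
Reagents that add atoms: (trimethylsilyl)diazomethane, C[Si](C)(C)C=[N+]=[N-]
Why: In the Colvin rearrangement the lithiated silyldiazomethane adds to the aldehyde, Peterson-type elimination gives a diazoalkene that loses N2, and a 1,2-hydrogen shift of the alkylidene carbene gives the terminal alkyne.

Step 8
Reactants: 10 1-ethynyl-4-(triisopropylsilyloxy)benzene
Product: 12 [(E)-2-Ar-ethenyl]boronic acid, via catechol boronate 11 (not isolated)
Conditions: catecholborane, THF, 65 °C; then H2O, rt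
Reagents that add atoms: catecholborane, B1Oc2ccccc2O1; water, O
Why: Hydroboration of a terminal alkyne with catecholborane is a syn, anti-Markovnikov addition that fixes the (E)-alkenylboron geometry, and water hydrolyses the catechol ester to the boronic acid.

Step 9
Reactants: 7 (2E,5S)-5-(tert-butyldimethylsilyloxy)-N-methoxy-N-methyl-7-Ar-hept-2-enamide; 12 [(E)-2-Ar-ethenyl]boronic acid (2.5 equiv)
Product: 13 (3R,5S)-5-(tert-butyldimethylsilyloxy)-N-methoxy-N-methyl-3-[(E)-2-Ar-ethenyl]-7-Ar-heptanamide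
Conditions: [Rh(OH)((S)-BINAP)]2 (3 mol % Rh), dioxane/H2O 10:1, 50 °C
Reagents that add atoms: none
Why: In this Hayashi–Miyaura conjugate addition transmetalation gives an alkenyl complex of monovalent rhodium that inserts the (E)-enamide, (S)-BINAP steers it to the α-si face to set Ca, and water protonates the oxa-π-allyl rhodium without base that could harm the silyl ethers.

Step 10
Reactants: 13 (3R,5S)-5-(tert-butyldimethylsilyloxy)-N-methoxy-N-methyl-3-[(E)-2-Ar-ethenyl]-7-Ar-heptanamide; 9 4-(triisopropylsilyloxy)benzaldehyde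
Product: 14 (3S,5S)-2-[Ar(hydroxy)methyl]-5-(tert-butyldimethylsilyloxy)-N-methoxy-N-methyl-3-[(E)-2-Ar-ethenyl]-7-Ar-heptanamide (mixture of diastereomers at C2 and at the new carbinol)
Conditions: LiN(i-Pr)2, THF, −78 °C; then 9, −78 °C
Reagents that add atoms: none
Why: In this lithium enolate aldol addition the Weinreb amide has a single enolisable carbon (C2, the future C3), so the aldehyde is attached regiospecifically, and the two new stereocentres do not matter because both disappear in step 11.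

Step 11
Reactants: 14 (3S,5S)-2-[Ar(hydroxy)methyl]-5-(tert-butyldimethylsilyloxy)-N-methoxy-N-methyl-3-[(E)-2-Ar-ethenyl]-7-Ar-heptanamide
Product: 16 (2E,3S,5S)-2-(Ar-methylidene)-5-(tert-butyldimethylsilyloxy)-N-methoxy-N-methyl-3-[(E)-2-Ar-ethenyl]-7-Ar-heptanamide, via mesylate 15 (not isolated)
Conditions: MsCl, Et3N, CH2Cl2, 0 °C; then DBU, 0 °C → rt
Reagents that add atoms: none
Why: β-Elimination of the benzylic mesylate, which is activated by the para-siloxy group, should give the conjugated trisubstituted alkene with the aryl group trans to the carbonyl (E), the geometry the diene terminus needs.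

Step 12
Reactants: 16 (2E,3S,5S)-2-(Ar-methylidene)-5-(tert-butyldimethylsilyloxy)-N-methoxy-N-methyl-3-[(E)-2-Ar-ethenyl]-7-Ar-heptanamide
Product: 17 (3E)-4-Ar-3-[(1E,3S,5S)-5-(tert-butyldimethylsilyloxy)-1,7-di-Ar-hept-1-en-3-yl]but-3-en-2-one
Conditions: MeMgBr, THF, 0 °C
Reagents that add atoms: methylmagnesium bromide, C[Mg]Br
Why: In the Weinreb ketone synthesis the chelated tetrahedral magnesium adduct resists a second addition and releases the methyl ketone only on work-up, while the hindered electron-rich β-aryl position disfavours conjugate addition.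

Step 13
Reactants: 17 (3E)-4-Ar-3-[(1E,3S,5S)-5-(tert-butyldimethylsilyloxy)-1,7-di-Ar-hept-1-en-3-yl]but-3-en-2-one
Product: 18 (3E)-4-Ar-3-[(1E,3S,5S)-5-(tert-butyldimethylsilyloxy)-1,7-di-Ar-hept-1-en-3-yl]-2-(triethylsilyloxy)buta-1,3-diene
Conditions: Et3SiOTf, Et3N, Et2O, −78 → −20 °C
Reagents that add atoms: triethylsilyl trifluoromethanesulfonate, CC[Si](CC)(CC)OS(=O)(=O)C(F)(F)F
Why: In this soft enolisation with O-silylation the silyl triflate activates the carbonyl and Et3N removes a proton from the methyl group, the only α-carbon bearing hydrogen, faster than the hindered γ-hydrogen at Ca, giving the cross-conjugated 2-siloxydiene with the arylidene geometry intact.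

Step 14
Reactants: 18 (3E)-4-Ar-3-[(1E,3S,5S)-5-(tert-butyldimethylsilyloxy)-1,7-di-Ar-hept-1-en-3-yl]-2-(triethylsilyloxy)buta-1,3-diene; 3 3-Ar-propanal (1.5 equiv)
Product: 19 (2R,6S)-2-Ar-6-(2-Ar-ethyl)-3-[(1E,3S,5S)-5-(tert-butyldimethylsilyloxy)-1,7-di-Ar-hept-1-en-3-yl]-4-(triethylsilyloxy)-5,6-dihydro-2H-pyran
Conditions: (1R,2S)-[CrCl(L)] (10 mol %), 4 Å MS, t-BuOMe, rt
Reagents that add atoms: none
Why: The Lewis-acidic chromium centre (trivalent chromium) binds the aldehyde oxygen of 3 and the s-cis diene adds across the C=O bond, either in one asynchronous [4+2] event or by Mukaiyama aldol addition followed by 6-endo oxa-Michael closure, and both paths end in the same dihydropyran. The closest known reaction is the chromium Schiff-base-catalysed hetero-Diels–Alder reaction of aliphatic aldehydes with 2-siloxy-1,3-dienes that carry alkyl groups at the diene termini; the 1-aryl-2-alkyl diene is a new member of that class. The oxane is the only ring closed, in a [4+2] (formally 6-endo) mode that forms C5–C6 and O1–C2 and leaves C3=C4 as the triethylsilyl enol ether, so C3 stays trigonal. C6 is set by the catalyst, whose ligand shields one enantioface of the bound aldehyde, and C2 is set relative to C6 by the endo transition state, in which the aldehyde chain and the outward (E)-aryl terminus end up cis on the new ring. The step needs aldehyde-face selectivity, endo selectivity and cycloaddition faster than hydrolysis of the enol silane: an unbranched aliphatic aldehyde (the best substrate class for this catalyst), the Ca substituent at the 2-position that pushes the diene into the s-cis form, the (E)-geometry of the aryl terminus and the 4 Å sieves should secure these. Ca lies outside the forming bonds and should exert only a minor bias that the catalyst overrides.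

Step 15
Reactants: 19 (2R,6S)-2-Ar-6-(2-Ar-ethyl)-3-[(1E,3S,5S)-5-(tert-butyldimethylsilyloxy)-1,7-di-Ar-hept-1-en-3-yl]-4-(triethylsilyloxy)-5,6-dihydro-2H-pyran
Product: 20 (2S,3R,6S)-2-Ar-6-(2-Ar-ethyl)-3-[(1E,3S,5S)-5-(tert-butyldimethylsilyloxy)-1,7-di-Ar-hept-1-en-3-yl]oxan-4-one
Conditions: CF3CO2H (0.2 equiv), wet CH2Cl2, 0 °C → rt
Reagents that add atoms: none
Why: Acid hydrolysis of the silyl enol ether protonates C3 and releases the C4 ketone, and acid-catalysed enolisation should equilibrate C3 to the isomer with the side chain equatorial and trans to the C2 aryl group, while catalytic acid leaves the TBS and TIPS ethers in place.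

Step 16
Reactants: 20 (2S,3R,6S)-2-Ar-6-(2-Ar-ethyl)-3-[(1E,3S,5S)-5-(tert-butyldimethylsilyloxy)-1,7-di-Ar-hept-1-en-3-yl]oxan-4-one
Product: 21 (2S,3S,4S,6S)-2-Ar-6-(2-Ar-ethyl)-3-[(1E,3S,5S)-5-(tert-butyldimethylsilyloxy)-1,7-di-Ar-hept-1-en-3-yl]oxan-4-ol
Conditions: LiBH(s-Bu)3, THF, −78 °C
Reagents that add atoms: none
Why: In this ketone reduction the bulky trialkylborohydride approaches the chair along the less hindered equatorial trajectory, which should deliver the axial C4 alcohol cis to the C3 side chain.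

Step 17
Reactants: 21 (2S,3S,4S,6S)-2-Ar-6-(2-Ar-ethyl)-3-[(1E,3S,5S)-5-(tert-butyldimethylsilyloxy)-1,7-di-Ar-hept-1-en-3-yl]oxan-4-ol
Product: 22 Blepharocalyxin C
Conditions: Bu4NF (excess), AcOH, THF, 0 °C → rt
Reagents that add atoms: none
Why: Fluoride-mediated desilylation, driven by the strong Si–F bond, removes the four aryl TIPS groups and the secondary TBS group in one operation, and acetic acid buffers the phenoxides so that the 2-aryl oxane and the styrene see no strong base.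

Compound list
1 | methyl 3-(4-hydroxyphenyl)propanoate | COC(=O)CCc1ccc(O)cc1 | starting material
2 | methyl 3-[4-(triisopropylsilyloxy)phenyl]propanoate | COC(=O)CCc1ccc(O[Si](C(C)C)(C(C)C)C(C)C)cc1 | intermediate
3 | 3-[4-(triisopropylsilyloxy)phenyl]propanal | O=CCCc1ccc(O[Si](C(C)C)(C(C)C)C(C)C)cc1 | intermediate
4 | (3S)-1-[4-(triisopropylsilyloxy)phenyl]hex-5-en-3-ol | C=CC[C@@H](O)CCc1ccc(O[Si](C(C)C)(C(C)C)C(C)C)cc1 | intermediate
5 | (3S)-3-(tert-butyldimethylsilyloxy)-1-[4-(triisopropylsilyloxy)phenyl]hex-5-ene | C=CC[C@@H](O[Si](C)(C)C(C)(C)C)CCc1ccc(O[Si](C(C)C)(C(C)C)C(C)C)cc1 | intermediate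
6 | N-methoxy-N-methylprop-2-enamide | C=CC(=O)N(C)OC | starting material
7 | (2E,5S)-5-(tert-butyldimethylsilyloxy)-N-methoxy-N-methyl-7-Ar-hept-2-enamide | CON(C)C(=O)/C=C/C[C@@H](O[Si](C)(C)C(C)(C)C)CCc1ccc(O[Si](C(C)C)(C(C)C)C(C)C)cc1 | intermediate
8 | 4-hydroxybenzaldehyde | O=Cc1ccc(O)cc1 | starting material
9 | 4-(triisopropylsilyloxy)benzaldehyde | O=Cc1ccc(O[Si](C(C)C)(C(C)C)C(C)C)cc1 | intermediate
10 | 1-ethynyl-4-(triisopropylsilyloxy)benzene | C#Cc1ccc(O[Si](C(C)C)(C(C)C)C(C)C)cc1 | intermediate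
11 | 2-[(E)-2-Ar-ethenyl]-1,3,2-benzodioxaborole | CC(C)[Si](C(C)C)(C(C)C)Oc1ccc(/C=C/B2Oc3ccccc3O2)cc1 | intermediate
12 | [(E)-2-Ar-ethenyl]boronic acid | CC(C)[Si](C(C)C)(C(C)C)Oc1ccc(/C=C/B(O)O)cc1 | intermediate
13 | (3R,5S)-5-(tert-butyldimethylsilyloxy)-N-methoxy-N-methyl-3-[(E)-2-Ar-ethenyl]-7-Ar-heptanamide | CON(C)C(=O)C[C@H](/C=C/c1ccc(O[Si](C(C)C)(C(C)C)C(C)C)cc1)C[C@@H](O[Si](C)(C)C(C)(C)C)CCc1ccc(O[Si](C(C)C)(C(C)C)C(C)C)cc1 | intermediate
14 | (3S,5S)-2-[Ar(hydroxy)methyl]-5-(tert-butyldimethylsilyloxy)-N-methoxy-N-methyl-3-[(E)-2-Ar-ethenyl]-7-Ar-heptanamide, mixture at C2 and CH(OH) | CON(C)C(=O)C(C(O)c1ccc(O[Si](C(C)C)(C(C)C)C(C)C)cc1)[C@H](/C=C/c1ccc(O[Si](C(C)C)(C(C)C)C(C)C)cc1)C[C@@H](O[Si](C)(C)C(C)(C)C)CCc1ccc(O[Si](C(C)C)(C(C)C)C(C)C)cc1 | intermediate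
15 | methanesulfonate of 14 | CON(C)C(=O)C(C(OS(C)(=O)=O)c1ccc(O[Si](C(C)C)(C(C)C)C(C)C)cc1)[C@H](/C=C/c1ccc(O[Si](C(C)C)(C(C)C)C(C)C)cc1)C[C@@H](O[Si](C)(C)C(C)(C)C)CCc1ccc(O[Si](C(C)C)(C(C)C)C(C)C)cc1 | intermediate
16 | (2E,3S,5S)-2-(Ar-methylidene)-5-(tert-butyldimethylsilyloxy)-N-methoxy-N-methyl-3-[(E)-2-Ar-ethenyl]-7-Ar-heptanamide | CON(C)C(=O)/C(=C/c1ccc(O[Si](C(C)C)(C(C)C)C(C)C)cc1)[C@H](/C=C/c1ccc(O[Si](C(C)C)(C(C)C)C(C)C)cc1)C[C@@H](O[Si](C)(C)C(C)(C)C)CCc1ccc(O[Si](C(C)C)(C(C)C)C(C)C)cc1 | intermediate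
17 | (3E)-4-Ar-3-[(1E,3S,5S)-5-(tert-butyldimethylsilyloxy)-1,7-di-Ar-hept-1-en-3-yl]but-3-en-2-one | CC(=O)/C(=C/c1ccc(O[Si](C(C)C)(C(C)C)C(C)C)cc1)[C@H](/C=C/c1ccc(O[Si](C(C)C)(C(C)C)C(C)C)cc1)C[C@@H](O[Si](C)(C)C(C)(C)C)CCc1ccc(O[Si](C(C)C)(C(C)C)C(C)C)cc1 | intermediate
18 | (3E)-4-Ar-3-[(1E,3S,5S)-5-(tert-butyldimethylsilyloxy)-1,7-di-Ar-hept-1-en-3-yl]-2-(triethylsilyloxy)buta-1,3-diene | C=C(O[Si](CC)(CC)CC)/C(=C/c1ccc(O[Si](C(C)C)(C(C)C)C(C)C)cc1)[C@H](/C=C/c1ccc(O[Si](C(C)C)(C(C)C)C(C)C)cc1)C[C@@H](O[Si](C)(C)C(C)(C)C)CCc1ccc(O[Si](C(C)C)(C(C)C)C(C)C)cc1 | intermediate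
19 | (2R,6S)-2-Ar-6-(2-Ar-ethyl)-3-[(1E,3S,5S)-5-(tert-butyldimethylsilyloxy)-1,7-di-Ar-hept-1-en-3-yl]-4-(triethylsilyloxy)-5,6-dihydro-2H-pyran | CC(C)[Si](C(C)C)(C(C)C)Oc1ccc(/C=C/[C@H](C[C@@H](O[Si](C)(C)C(C)(C)C)CCc2ccc(O[Si](C(C)C)(C(C)C)C(C)C)cc2)C2=C(O[Si](CC)(CC)CC)C[C@H](CCc3ccc(O[Si](C(C)C)(C(C)C)C(C)C)cc3)O[C@@H]2c2ccc(O[Si](C(C)C)(C(C)C)C(C)C)cc2)cc1 | intermediate
20 | (2S,3R,6S)-2-Ar-6-(2-Ar-ethyl)-3-[(1E,3S,5S)-5-(tert-butyldimethylsilyloxy)-1,7-di-Ar-hept-1-en-3-yl]oxan-4-one | CC(C)[Si](C(C)C)(C(C)C)Oc1ccc(/C=C/[C@H](C[C@@H](O[Si](C)(C)C(C)(C)C)CCc2ccc(O[Si](C(C)C)(C(C)C)C(C)C)cc2)[C@@H]2[C@@H](c3ccc(O[Si](C(C)C)(C(C)C)C(C)C)cc3)O[C@@H](CCc3ccc(O[Si](C(C)C)(C(C)C)C(C)C)cc3)CC2=O)cc1 | intermediate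
21 | (2S,3S,4S,6S)-2-Ar-6-(2-Ar-ethyl)-3-[(1E,3S,5S)-5-(tert-butyldimethylsilyloxy)-1,7-di-Ar-hept-1-en-3-yl]oxan-4-ol | CC(C)[Si](C(C)C)(C(C)C)Oc1ccc(/C=C/[C@H](C[C@@H](O[Si](C)(C)C(C)(C)C)CCc2ccc(O[Si](C(C)C)(C(C)C)C(C)C)cc2)[C@@H]2[C@@H](c3ccc(O[Si](C(C)C)(C(C)C)C(C)C)cc3)O[C@@H](CCc3ccc(O[Si](C(C)C)(C(C)C)C(C)C)cc3)C[C@@H]2O)cc1 | intermediate
22 | Blepharocalyxin C, (2S,3S,4S,6S)-3-[(1E,3S,5S)-5-hydroxy-1,7-bis(4-hydroxyphenyl)hept-1-en-3-yl]-2-(4-hydroxyphenyl)-6-[2-(4-hydroxyphenyl)ethyl]oxan-4-ol | Oc1ccc(/C=C/[C@H](C[C@@H](O)CCc2ccc(O)cc2)[C@@H]2[C@@H](c3ccc(O)cc3)O[C@@H](CCc3ccc(O)cc3)C[C@@H]2O)cc1 | target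

Total step count: 17. Longest linear sequence: 14 steps (1 → 2 → 3 → 4 → 5 → 7 → 13 → 14 → 16 → 17 → 18 → 19 → 20 → 21 → 22).

Steps most likely to fail

Step 14. The hindered, styrene-conjugated diene may add so slowly that hydrolysis of the enol silane takes over, or endo and facial selectivity may erode. The fallback is a stepwise aldol and oxa-Michael sequence that sets out from 17 (with 3) and returns at 20, by-passing 18 and 19. Methyl ketone 17 would be enolised at its methyl group with (−)-Ipc2BCl/Et3N (the reagent enantiomer taken to give the (S)-carbinol) and the boron enolate added to aldehyde 3 in a reagent-controlled aldol reaction, giving the (1E,5S)-5-hydroxy-1,7-di-Ar-2-[(1E,3S,5S)-5-(tert-butyldimethylsilyloxy)-1,7-di-Ar-hept-1-en-3-yl]hept-1-en-3-one F1. Acid-catalysed 6-endo oxa-Michael closure (Amberlyst-15, CH2Cl2) under thermodynamic control should then give the all-equatorial ketone 20.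

Step 9. Insertion into the weakly electrophilic enamide may be slow, so that protodeboronation of 12 consumes the reagent or the higher temperature needed lowers face selectivity. The fallback changes the acceptor class; it sets out from 5 and returns at 13. Cross-metathesis of 5 with methyl acrylate would give methyl (2E,5S)-5-(tert-butyldimethylsilyloxy)-7-Ar-hept-2-enoate F2, an enoate of the class for which the rhodium/BINAP addition is best established. Addition of 12 under the conditions of step 9 would give methyl (3R,5S)-5-(tert-butyldimethylsilyloxy)-3-[(E)-2-Ar-ethenyl]-7-Ar-heptanoate F3, and aminolysis with Me(MeO)NH·HCl/i-PrMgCl would give 13.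

Step 11. Elimination at the amide oxidation level may not pass through an enolate, so the two aldol diastereomers could deliver both alkene geometries, and only the (E)-isomer can reach the reactive s-cis diene. The fallback moves the elimination to the ketone level; it sets out from 14 and returns at 17. Excess MeMgBr would be added to hydroxy amide 14 first, giving 4-Ar-4-hydroxy-3-[(1E,3S,5S)-5-(tert-butyldimethylsilyloxy)-1,7-di-Ar-hept-1-en-3-yl]butan-2-one F4. Its methanesulfonate F5 (MsCl, Et3N) should then eliminate by an E1cB path through the ketone enolate, which funnels both diastereomers to the more stable (E)-enone 17.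

Further compounds
F1 | step 14 | (1E,5S)-5-hydroxy-1,7-di-Ar-2-[(1E,3S,5S)-5-(tert-butyldimethylsilyloxy)-1,7-di-Ar-hept-1-en-3-yl]hept-1-en-3-one | O=C(C[C@@H](O)CCc1ccc(O[Si](C(C)C)(C(C)C)C(C)C)cc1)/C(=C/c1ccc(O[Si](C(C)C)(C(C)C)C(C)C)cc1)[C@H](/C=C/c1ccc(O[Si](C(C)C)(C(C)C)C(C)C)cc1)C[C@@H](O[Si](C)(C)C(C)(C)C)CCc1ccc(O[Si](C(C)C)(C(C)C)C(C)C)cc1
F2 | step 9 | methyl (2E,5S)-5-(tert-butyldimethylsilyloxy)-7-Ar-hept-2-enoate | COC(=O)/C=C/C[C@@H](O[Si](C)(C)C(C)(C)C)CCc1ccc(O[Si](C(C)C)(C(C)C)C(C)C)cc1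
F3 | step 9 | methyl (3R,5S)-5-(tert-butyldimethylsilyloxy)-3-[(E)-2-Ar-ethenyl]-7-Ar-heptanoate | COC(=O)C[C@H](/C=C/c1ccc(O[Si](C(C)C)(C(C)C)C(C)C)cc1)C[C@@H](O[Si](C)(C)C(C)(C)C)CCc1ccc(O[Si](C(C)C)(C(C)C)C(C)C)cc1
F4 | step 11 | 4-Ar-4-hydroxy-3-[(1E,3S,5S)-5-(tert-butyldimethylsilyloxy)-1,7-di-Ar-hept-1-en-3-yl]butan-2-one (diastereomer mixture) | CC(=O)C(C(O)c1ccc(O[Si](C(C)C)(C(C)C)C(C)C)cc1)[C@H](/C=C/c1ccc(O[Si](C(C)C)(C(C)C)C(C)C)cc1)C[C@@H](O[Si](C)(C)C(C)(C)C)CCc1ccc(O[Si](C(C)C)(C(C)C)C(C)C)cc1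
F5 | step 11 | methanesulfonate of F4 | CC(=O)C(C(OS(C)(=O)=O)c1ccc(O[Si](C(C)C)(C(C)C)C(C)C)cc1)[C@H](/C=C/c1ccc(O[Si](C(C)C)(C(C)C)C(C)C)cc1)C[C@@H](O[Si](C)(C)C(C)(C)C)CCc1ccc(O[Si](C(C)C)(C(C)C)C(C)C)cc1
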